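Compound numbers are those of the list after the steps. The ring positions O1 and C2 to C5 of the target oxolane are used for the same atoms in every intermediate.

## Analysis of the target

Agastinol (25) is a lignan built on one oxolane ring (O1, C2 to C5), with a 4-hydroxy-3-methoxyphenyl group on C2, a CH2O arm acylated by 4-hydroxybenzoic acid on C3, a 4-hydroxy-3-methoxybenzyl group on C4 and an unsubstituted C5. C2, C3 and C4 are contiguous stereocentres, (2R,3S,4S): the C2 aryl group is trans to the C3 arm, and the C3 and C4 arms are cis. The 3,4-cis relationship is the less stable one and cannot be restored once lost, whereas C2 is a benzylic carbon para to oxygen that ionises readily and returns to the 2,3-trans arrangement. The same ease of ionisation makes C2–O1 the weak bond: acid can open it and let the C4 arene close an aryltetralin, and hydrogenolysis can cleave it. Three phenols and a single ester on one particular primary oxygen mean that the C3 oxygen must stay distinguishable from the C5 oxygen and from the phenols throughout. The difficulty is therefore to fix the absolute configuration of a ring whose only functional group is its ether oxygen, and to make the cis pair under kinetic control. The plan rests on one observation: C2, C3, C4 and C5 form an unbroken four-carbon chain whose two ends are both bonded to O1, so removing O1 and joining C2 to C5 leaves a 2-aryl-3-(oxymethyl)cyclobutanone with C5 as the carbonyl carbon, the product pattern of a ketene-type [2+2] cycloaddition followed by Baeyer–Villiger oxygen insertion.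

## Retrosynthetic reasoning

**Phenols and ester.** The three phenols of 25 are masked as benzyl ethers in 24, so that one hydrogenolysis ends the synthesis. The ester C–O bond of 24 is cut to alcohol 22 and acid 23. The ester is thus put on at a stage where exactly one hydroxyl is free.

**Oxolane ring.** Alcohol 22 comes from silyl ether 21, and the ring of 21 is opened at O1 to the 1,4-diol 20. Forward, the benzylic hydroxyl at C2 ionises under acid and the C5 hydroxyl closes the ring; C2 settles trans to the C3 arm. The cut is made here because it turns the ether into the reduction product of a lactone, 19, in which C5 is a carbonyl carbon and can activate C4.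

**C4 side chain.** In 19 the bond between C4 and the benzylic CH2 is cut, through arylidene lactone 18, to lactone 12 and aldehyde 14. Direct alkylation of the enolate of 12 would put the benzyl group trans to the C3 arm. Condensation followed by hydrogenation from the face opposite the C3 arm gives the cis isomer instead, which is why the bond is made as a C=C first.

**O1.** Lactone 12 is traced back to cyclobutanone 11 by removing O1 from between C2 and C5. The forward Baeyer–Villiger step must migrate the aryl-bearing carbon, not the C4 methylene, and keep its configuration. The gain is a carbocycle whose two ring bonds can be made in one cycloaddition.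

**Cyclobutane.** In 11 the C4–C5 and C2–C3 bonds are cut, giving amide 6 (as its keteniminium ion) and alkene 8. The forward step has to place the oxymethyl arm on C3 rather than C4, and has to set C3 in the absolute sense under control of the C2-symmetric pyrrolidine on nitrogen. C2 follows by equilibration.

**Building blocks.** Amide 6 is made from acid 3 and amine 4, and 3 from homovanillic acid 1. Alkene 8 comes from allyl alcohol 7, and aldehyde 14 from vanillin 13.

## Alternatives that were turned down

**Alternative 1:** The bond from C4 to the benzylic carbon and the C2–C3 bond are made on a chiral butenolide.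
- Key step: the lithium anion of aryl dithiane A3 adds 1,4 to the menthyl acetal butenolide A2, anti to the acetal oxygen. The lactone enolate is then trapped in the same flask by aldehyde 14, anti to the new substituent, giving the trans,trans lactone A1. When the ring is later redrawn through C2, this trans relationship becomes the 3,4-cis relationship of the target.
- For: three components, two C–C bonds and all carbons of the skeleton in one operation, with an auxiliary whose sense of induction is well understood. On convergence and on certainty of absolute configuration this is stronger than the cyclobutanone plan, and it is also shorter overall.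
- Against: A1 has the wrong oxidation level at three carbons. The dithiane must be removed reductively over nickel in a molecule with aryl benzyl ethers and a benzylic carbinol. Both the acetal carbon (future C5) and the lactone carbonyl (future CH2O arm) must be taken down to alcohols. The resulting triol has two primary hydroxyls that are told apart only by the ring closure, and the oxolane is closed by the same acid cyclisation as here, so that risk is not avoided.
- Comparison: the chosen plan offers a sulfur-free sequence and a C3 oxygen that is differentiated as a silyl ether from the first step. C5 needs a single hydride reduction, and the auxiliary is returned by simple hydrolysis.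

**Alternative 2:** The ring bond C3–C4 and the bond from the benzylic CH2 to its arene are made in a radical cascade.
- Key step: a nickel catalyst (NiCl2·glyme, a bipyridine ligand, zinc as reductant) abstracts iodine from the acyclic iodo allyl ether A5. The C3 radical closes 5-exo onto the allyl group, and the exocyclic primary radical is arylated through nickel with aryl iodide A6 to give oxolane A4.
- For: A4 is three steps from the target, so this is clearly the shortest route after the key step. The chair-like transition state of 5-exo closure predicts the required 2,3-trans-3,4-cis isomer as the major one.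
- Against: A5 needs its own enantioselective synthesis of the C2 ether centre. C3 and C4 are both set in one kinetically controlled event from that single centre with no chance of correction, and diastereomeric oxolanes of this kind are hard to separate. Arylation of the primary radical must also outrun hydrogen abstraction.
- Comparison: the chosen plan is longer, but it sets each stereocentre in a separate step with its own control element and can purify at crystalline lactone stages.

**Alternative 3:** The C3 arm and the C4 benzylic carbon are introduced together as the two carbons of an alkyne.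
- Key step: a cobalt catalyst (CoBr2, a bisphosphine, zinc) joins arylalkyne A9 across C3=C4 of the 2-aryl-2,5-dihydrofuran A8, itself available by enantioselective Heck arylation. This gives the cis-fused cyclobutene A7, anti to the C2 aryl group; ozonolysis then gives an aldehyde on C3 and an aryl ketone on C4.
- For: the absolute configuration comes from a catalytic asymmetric step, and the cis ring fusion guarantees the 3,4-cis pair. Both points are stronger than a stoichiometric auxiliary and a face-selective hydrogenation.
- Against: the two alkene carbons of A8 differ only by the distant aryl group, so nothing secures which alkyne carbon bonds to C3. Ozone must spare two electron-rich arenes. The cis keto-aldehyde is epimerisable at both C3 and C4. The aryl ketone must be reduced to CH2 without cleaving the benzylic C2–O1 bond.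
- Comparison: the step count is no lower than here. The chosen plan has a regiochemistry fixed by cation stability and never places a carbonyl on the C3 arm.

Key step: step 4

Assumption: the (2R,5R)-pyrrolidine 4 is taken to steer the cycloaddition to the (3R)-cyclobutanone 11 (C3 of the target S). This sense of induction is not established for this pair of partners; if it proves opposite, the (2S,5S)-amine is used with no other change.

## Route

Step 1
Reactants: 1 homovanillic acid
Product: 3 2-(4-benzyloxy-3-methoxyphenyl)acetic acid, via benzyl ester 2 (not isolated)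
Conditions: BnBr (2.3 equiv), K2CO3, DMF, 60 °C; then aq. NaOH, MeOH, 60 °C; then aq. HCl
Reagents that add atoms: benzyl bromide, BrCc1ccccc1; sodium hydroxide, [Na+].[OH-] (one carboxyl oxygen of 3 after saponification)
Why: Williamson O-alkylation of phenoxide and carboxylate, then saponification of the benzyl ester in the same pot; the aryl benzyl ether is inert to hydroxide, so only the phenol stays protected.

Step 2
Reactants: 3 2-(4-benzyloxy-3-methoxyphenyl)acetic acid; 4 (2R,5R)-2,5-dimethylpyrrolidine
Product: 6 2-(4-benzyloxy-3-methoxyphenyl)-1-[(2R,5R)-2,5-dimethylpyrrolidin-1-yl]ethan-1-one, via acid chloride 5 (not isolated)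
Conditions: (COCl)2, DMF (cat.), CH2Cl2, 0 °C to rt; concentrate; then 4, Et3N, CH2Cl2, 0 °C to rt
Reagents that add atoms: oxalyl chloride, O=C(Cl)C(=O)Cl (chlorine of intermediate 5 only; no atom of it remains in 6)
Why: Amide formation through the acid chloride, the reliable way to acylate a hindered 2,5-disubstituted pyrrolidine; the amine stereocentres are not involved.

Step 3
Reactants: 7 allyl alcohol
Product: 8 allyl triisopropylsilyl ether
Conditions: TIPSCl, imidazole, CH2Cl2, 0 °C to rt
Reagents that add atoms: chlorotriisopropylsilane, CC(C)[Si](Cl)(C(C)C)C(C)C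
Why: Standard silylation of a primary alcohol; the triisopropylsilyl group is chosen because its bulk shields the ether oxygen from electrophiles in step 4 and because it survives peracid, amide base, LiAlH4 and anhydrous sulfonic acid, yet leaves with fluoride.

Step 4
Reactants: 6 2-(4-benzyloxy-3-methoxyphenyl)-1-[(2R,5R)-2,5-dimethylpyrrolidin-1-yl]ethan-1-one; 8 allyl triisopropylsilyl ether
Product: 11 (2R,3R)-2-(4-benzyloxy-3-methoxyphenyl)-3-[(triisopropylsilyloxy)methyl]cyclobutan-1-one, via keteniminium triflate 9 (not isolated), via cyclobutaniminium triflate 10 (not isolated)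
Conditions: Tf2O (1.2 equiv), 2,4,6-collidine (1.3 equiv), 8 (3 equiv), ClCH2CH2Cl, −20 °C to 80 °C; then aq. NaHCO3, THF, 40 °C
Reagents that add atoms: water, O (carbonyl oxygen of 11); triflic anhydride, O=S(=O)(OS(=O)(=O)C(F)(F)F)C(F)(F)F (triflate counter-ion of 9 and 10 only)
Why: Tf2O O-sulfonylates amide 6 and collidine removes the benzylic proton with loss of triflate, giving the α-aryl keteniminium ion 9; its sp carbon (future C5) is attacked by the terminal carbon of 8 (future C4), and the cation developing at the internal carbon (future C3) is captured by the enamine carbon (future C2), so the cyclobutane is closed stepwise by a 4-exo attack of the enamine on the cation. The closest known reaction type is the [2+2] cycloaddition of keteniminium salts, made from tertiary amides with Tf2O and collidine, to unactivated alkenes, including amides of C2-symmetric 2,5-dimethylpyrrolidine. Regiochemistry follows from the preference for the secondary over the primary cation, which puts the silyloxymethyl arm on C3 next to the aryl-bearing C2. C3 is the stereocentre that counts: it is set under control of the pyrrolidine, whose two methyl groups flank the plane in which the alkene must approach the C=N+ carbon and so decide on which side the CH2OTIPS arm is carried (sense assumed, see above). C2 is controlled thermodynamically: it is benzylic and α to the iminium carbon and then to the ketone, and bicarbonate equilibrates it to the isomer with the aryl group trans to the C3 arm. The step needs ion 9 to react with the alkene faster than with its own enamine form, the ether oxygen or the electron-rich ring; the excess of 8, the bulk of the silyl group on oxygen and the absence of any free OH or NH are what the substrates contribute to this. Aqueous bicarbonate hydrolyses iminium salt 10 to ketone 11 and releases amine 4 for recovery.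

Step 5
Reactants: 11 (2R,3R)-2-(4-benzyloxy-3-methoxyphenyl)-3-[(triisopropylsilyloxy)methyl]cyclobutan-1-one
Product: 12 (4S,5R)-5-(4-benzyloxy-3-methoxyphenyl)-4-[(triisopropylsilyloxy)methyl]oxolan-2-one
Conditions: mCPBA (1.2 equiv), NaHCO3, CH2Cl2, 0 °C
Reagents that add atoms: 3-chloroperbenzoic acid, O=C(OO)c1cccc(Cl)c1
Why: Baeyer–Villiger oxidation of a strained ketone, fast enough at 0 °C to precede oxidation of the arenes; the secondary benzylic carbon C2, which best carries positive charge, migrates in preference to the C4 methylene and does so with retention, so O1 takes the place of C5 on C2.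

Step 6
Reactants: 13 vanillin
Product: 14 4-benzyloxy-3-methoxybenzaldehyde
Conditions: BnBr, K2CO3, DMF, rt
Reagents that add atoms: benzyl bromide, BrCc1ccccc1
Why: Williamson ether synthesis on the phenol; the aldehyde is untouched.

Step 7
Reactants: 12 (4S,5R)-5-(4-benzyloxy-3-methoxyphenyl)-4-[(triisopropylsilyloxy)methyl]oxolan-2-one; 14 4-benzyloxy-3-methoxybenzaldehyde
Product: 16 (3S,4S,5R)-3-[(4-benzyloxy-3-methoxyphenyl)(hydroxy)methyl]-5-(4-benzyloxy-3-methoxyphenyl)-4-[(triisopropylsilyloxy)methyl]oxolan-2-one (carbinol epimers), via lithium enolate 15 (not isolated)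
Conditions: LiN(i-Pr)2 (LDA, 1.1 equiv), THF, −78 °C; then 14, −78 °C; AcOH quench
Reagents that add atoms: lithium diisopropylamide, [Li+].CC(C)[N-]C(C)C (lithium of intermediate 15 only)
Why: Aldol addition of a lactone enolate; C4 is the only enolisable position and the aldehyde adds anti to the C3 arm, but neither new stereocentre matters because both are removed in step 8.

Step 8
Reactants: 16 (3S,4S,5R)-3-[(4-benzyloxy-3-methoxyphenyl)(hydroxy)methyl]-5-(4-benzyloxy-3-methoxyphenyl)-4-[(triisopropylsilyloxy)methyl]oxolan-2-one
Product: 18 (3E,4S,5R)-3-(4-benzyloxy-3-methoxybenzylidene)-5-(4-benzyloxy-3-methoxyphenyl)-4-[(triisopropylsilyloxy)methyl]oxolan-2-one, via mesylate 17 (not isolated)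
Conditions: MsCl, Et3N, CH2Cl2, 0 °C; then DBU, 0 °C to rt
Reagents that add atoms: methanesulfonyl chloride, CS(=O)(=O)Cl (mesyl group of intermediate 17 only)
Why: Sulfonylation and E1cB elimination through the lactone enolate give the conjugated arylidene lactone as the E isomer (aryl away from the carbonyl); exposure to DBU is kept short and cold so that the vinylogous proton on C3 is not removed.

Step 9
Reactants: 18 (3E,4S,5R)-3-(4-benzyloxy-3-methoxybenzylidene)-5-(4-benzyloxy-3-methoxyphenyl)-4-[(triisopropylsilyloxy)methyl]oxolan-2-one
Product: 19 (3S,4S,5R)-3-(4-benzyloxy-3-methoxybenzyl)-5-(4-benzyloxy-3-methoxyphenyl)-4-[(triisopropylsilyloxy)methyl]oxolan-2-one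
Conditions: H2 (1 atm), 10% Pd/C, Ph2S (0.01 equiv), EtOAc, rt
Reagents that add atoms: none
Why: Heterogeneous syn-hydrogenation; in the E-arylidene lactone allylic 1,3-strain against the aryl group turns the C3 arm pseudoaxial, so the bulky silyloxymethyl group covers one face and hydrogen reaches C4 from the other, which leaves the new benzyl group cis to the C3 arm (C4 of the target, S). Diphenyl sulfide tempers the palladium so that the aryl benzyl ethers and the benzylic lactone C–O bond are not hydrogenolysed.

Step 10
Reactants: 19 (3S,4S,5R)-3-(4-benzyloxy-3-methoxybenzyl)-5-(4-benzyloxy-3-methoxyphenyl)-4-[(triisopropylsilyloxy)methyl]oxolan-2-one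
Product: 20 (1R,2S,3S)-3-(4-benzyloxy-3-methoxybenzyl)-1-(4-benzyloxy-3-methoxyphenyl)-2-[(triisopropylsilyloxy)methyl]butane-1,4-diol
Conditions: LiAlH4, THF, 0 °C
Reagents that add atoms: none
Why: Hydride reduction of the lactone to the 1,4-diol; hydride addition to the carbonyl is much faster than enolisation, so the cis C3/C4 pair is kept, no bond to C2 is broken, and silyl and benzyl ethers are inert.

Step 11
Reactants: 20 (1R,2S,3S)-3-(4-benzyloxy-3-methoxybenzyl)-1-(4-benzyloxy-3-methoxyphenyl)-2-[(triisopropylsilyloxy)methyl]butane-1,4-diol
Product: 21 (2R,3S,4S)-4-(4-benzyloxy-3-methoxybenzyl)-2-(4-benzyloxy-3-methoxyphenyl)-3-[(triisopropylsilyloxy)methyl]oxolane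
Conditions: CSA (0.1 equiv), CH2Cl2, 0 °C
Reagents that add atoms: none
Why: Acid-catalysed cycloetherification, the usual closure of this lignan class: the para-alkoxybenzylic alcohol ionises and the C5 hydroxyl closes the ring 5-exo on the cation; C2 is re-formed with the aryl group trans to the C3 arm because the all-cis alternative is strongly disfavoured, which is also the configuration carried in from 11. The silyl ether keeps the C3 oxygen out of the reaction.

Step 12
Reactants: 21 (2R,3S,4S)-4-(4-benzyloxy-3-methoxybenzyl)-2-(4-benzyloxy-3-methoxyphenyl)-3-[(triisopropylsilyloxy)methyl]oxolane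
Product: 22 [(2R,3S,4S)-4-(4-benzyloxy-3-methoxybenzyl)-2-(4-benzyloxy-3-methoxyphenyl)oxolan-3-yl]methanol
Conditions: TBAF, THF, 0 °C to rt
Reagents that add atoms: none
Why: Fluoride-driven desilylation; nothing else in the molecule reacts with fluoride.

Step 13
Reactants: 22 [(2R,3S,4S)-4-(4-benzyloxy-3-methoxybenzyl)-2-(4-benzyloxy-3-methoxyphenyl)oxolan-3-yl]methanol; 23 4-benzyloxybenzoic acid
Product: 24 [(2R,3S,4S)-4-(4-benzyloxy-3-methoxybenzyl)-2-(4-benzyloxy-3-methoxyphenyl)oxolan-3-yl]methyl 4-benzyloxybenzoate
Conditions: EDC·HCl, DMAP, CH2Cl2, rt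
Reagents that add atoms: none
Why: Steglich esterification of the only free hydroxyl, a primary alcohol; neutral conditions leave the acid-sensitive C2–O1 bond alone.

Step 14
Reactants: 24 [(2R,3S,4S)-4-(4-benzyloxy-3-methoxybenzyl)-2-(4-benzyloxy-3-methoxyphenyl)oxolan-3-yl]methyl 4-benzyloxybenzoate
Product: 25 agastinol
Conditions: H2 (1 atm), 10% Pd/C, EtOAc, rt
Reagents that add atoms: none
Why: Hydrogenolysis of the three aryl benzyl ethers, which cleave much faster than the benzylic dialkyl ether C2–O1 in a neutral aprotic solvent; the reaction is stopped once the last benzyl group is gone and no stereocentre is touched.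

## Compound list

1 | homovanillic acid | COc1cc(CC(=O)O)ccc1O | starting material
2 | benzyl 2-(4-benzyloxy-3-methoxyphenyl)acetate (formed in the flask in step 1) | COc1cc(CC(=O)OCc2ccccc2)ccc1OCc1ccccc1 | intermediate
3 | 2-(4-benzyloxy-3-methoxyphenyl)acetic acid | COc1cc(CC(=O)O)ccc1OCc1ccccc1 | intermediate
4 | (2R,5R)-2,5-dimethylpyrrolidine | C[C@@H]1CC[C@@H](C)N1 | starting material
5 | 2-(4-benzyloxy-3-methoxyphenyl)acetyl chloride (formed in the flask in step 2) | COc1cc(CC(=O)Cl)ccc1OCc1ccccc1 | intermediate
6 | 2-(4-benzyloxy-3-methoxyphenyl)-1-[(2R,5R)-2,5-dimethylpyrrolidin-1-yl]ethan-1-one | COc1cc(CC(=O)N2[C@H](C)CC[C@H]2C)ccc1OCc1ccccc1 | intermediate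
7 | allyl alcohol | C=CCO | starting material
8 | allyl triisopropylsilyl ether | C=CCO[Si](C(C)C)(C(C)C)C(C)C | intermediate
9 | (2R,5R)-1-[2-(4-benzyloxy-3-methoxyphenyl)ethenylidene]-2,5-dimethylpyrrolidinium triflate (keteniminium salt, formed in the flask in step 4) | COc1cc(C=C=[N+]2[C@H](C)CC[C@H]2C)ccc1OCc1ccccc1.[O-]S(=O)(=O)C(F)(F)F | intermediate
10 | (2R,5R)-1-[(2R,3R)-2-(4-benzyloxy-3-methoxyphenyl)-3-(triisopropylsilyloxymethyl)cyclobutylidene]-2,5-dimethylpyrrolidinium triflate (formed in the flask in step 4; C2 epimers converge) | C[C@@H]1CC[C@@H](C)[N+]1=C2C[C@@H](CO[Si](C(C)C)(C(C)C)C(C)C)[C@@H]2c3ccc(OCc4ccccc4)c(OC)c3.[O-]S(=O)(=O)C(F)(F)F | intermediate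
11 | (2R,3R)-2-(4-benzyloxy-3-methoxyphenyl)-3-[(triisopropylsilyloxy)methyl]cyclobutan-1-one (trans) | O=C1C[C@@H](CO[Si](C(C)C)(C(C)C)C(C)C)[C@@H]1c1ccc(OCc2ccccc2)c(OC)c1 | intermediate
12 | (4S,5R)-5-(4-benzyloxy-3-methoxyphenyl)-4-[(triisopropylsilyloxy)methyl]oxolan-2-one (trans) | O=C1C[C@@H](CO[Si](C(C)C)(C(C)C)C(C)C)[C@H](c2ccc(OCc3ccccc3)c(OC)c2)O1 | intermediate
13 | vanillin | COc1cc(C=O)ccc1O | starting material
14 | 4-benzyloxy-3-methoxybenzaldehyde | COc1cc(C=O)ccc1OCc1ccccc1 | intermediate
15 | lithium enolate of 12 (formed in the flask in step 7) | [Li+].[O-]C1=C[C@@H](CO[Si](C(C)C)(C(C)C)C(C)C)[C@H](c2ccc(OCc3ccccc3)c(OC)c2)O1 | intermediate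
16 | (3S,4S,5R)-3-[(4-benzyloxy-3-methoxyphenyl)(hydroxy)methyl]-5-(4-benzyloxy-3-methoxyphenyl)-4-[(triisopropylsilyloxy)methyl]oxolan-2-one, carbinol epimers | O=C1[C@H](C(O)c2ccc(OCc3ccccc3)c(OC)c2)[C@@H](CO[Si](C(C)C)(C(C)C)C(C)C)[C@H](c2ccc(OCc3ccccc3)c(OC)c2)O1 | intermediate
17 | methanesulfonate of 16 (formed in the flask in step 8) | O=C1[C@H](C(OS(C)(=O)=O)c2ccc(OCc3ccccc3)c(OC)c2)[C@@H](CO[Si](C(C)C)(C(C)C)C(C)C)[C@H](c2ccc(OCc3ccccc3)c(OC)c2)O1 | intermediate
18 | (3E,4S,5R)-3-(4-benzyloxy-3-methoxybenzylidene)-5-(4-benzyloxy-3-methoxyphenyl)-4-[(triisopropylsilyloxy)methyl]oxolan-2-one | O=C1/C(=C/c2ccc(OCc3ccccc3)c(OC)c2)[C@@H](CO[Si](C(C)C)(C(C)C)C(C)C)[C@H](c2ccc(OCc3ccccc3)c(OC)c2)O1 | intermediate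
19 | (3S,4S,5R)-3-(4-benzyloxy-3-methoxybenzyl)-5-(4-benzyloxy-3-methoxyphenyl)-4-[(triisopropylsilyloxy)methyl]oxolan-2-one (3,4-cis, 4,5-trans) | O=C1[C@@H](Cc2ccc(OCc3ccccc3)c(OC)c2)[C@@H](CO[Si](C(C)C)(C(C)C)C(C)C)[C@H](c2ccc(OCc3ccccc3)c(OC)c2)O1 | intermediate
20 | (1R,2S,3S)-3-(4-benzyloxy-3-methoxybenzyl)-1-(4-benzyloxy-3-methoxyphenyl)-2-[(triisopropylsilyloxy)methyl]butane-1,4-diol | OC[C@@H](Cc1ccc(OCc2ccccc2)c(OC)c1)[C@@H](CO[Si](C(C)C)(C(C)C)C(C)C)[C@@H](O)c1ccc(OCc2ccccc2)c(OC)c1 | intermediate
21 | (2R,3S,4S)-4-(4-benzyloxy-3-methoxybenzyl)-2-(4-benzyloxy-3-methoxyphenyl)-3-[(triisopropylsilyloxy)methyl]oxolane | COc1cc(C[C@@H]2CO[C@@H](c3ccc(OCc4ccccc4)c(OC)c3)[C@@H]2CO[Si](C(C)C)(C(C)C)C(C)C)ccc1OCc1ccccc1 | intermediate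
22 | [(2R,3S,4S)-4-(4-benzyloxy-3-methoxybenzyl)-2-(4-benzyloxy-3-methoxyphenyl)oxolan-3-yl]methanol | COc1cc(C[C@@H]2CO[C@@H](c3ccc(OCc4ccccc4)c(OC)c3)[C@@H]2CO)ccc1OCc1ccccc1 | intermediate
23 | 4-benzyloxybenzoic acid | O=C(O)c1ccc(OCc2ccccc2)cc1 | starting material
24 | [(2R,3S,4S)-4-(4-benzyloxy-3-methoxybenzyl)-2-(4-benzyloxy-3-methoxyphenyl)oxolan-3-yl]methyl 4-benzyloxybenzoate | COc1cc(C[C@@H]2CO[C@@H](c3ccc(OCc4ccccc4)c(OC)c3)[C@@H]2COC(=O)c2ccc(OCc3ccccc3)cc2)ccc1OCc1ccccc1 | intermediate
25 | agastinol, [(2R,3S,4S)-4-(4-hydroxy-3-methoxybenzyl)-2-(4-hydroxy-3-methoxyphenyl)oxolan-3-yl]methyl 4-hydroxybenzoate | COc1cc(C[C@@H]2CO[C@@H](c3ccc(O)c(OC)c3)[C@@H]2COC(=O)c2ccc(O)cc2)ccc1O | target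

## Step count and stereochemical account

- Total: 14 steps.
- Longest linear sequence: 12 steps from homovanillic acid 1 (steps 1, 2, 4, 5, 7 to 14). Steps 3 and 6 are one-step side branches.
- C3 is set in step 4 by the auxiliary and is never epimerisable afterwards except through the vinylogous proton of 18.
- C4 is set in step 9 under control of C3.
- C2 is set trans to C3 in step 4, carried with retention through steps 5 and 10, and re-formed trans to C3 in step 11. The ionising and the retentive pathway lead to the same isomer.

## Least certain steps and fallbacks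

**Step 4 (key step).** The most likely failure is slow capture of the monosubstituted keteniminium ion by an alkene that the allylic oxygen deactivates inductively. Self-condensation of the ion with its enamine form, or electrophilic attack on the electron-rich ring, could then take over. Facial control may also be incomplete or reversed, which would lower the enantiomeric purity of everything downstream.

The fallback makes the C2–C3 bond by an aldol reaction and takes O1 from the aldehyde oxygen, with no cyclobutane. It sets out from aldehyde 14 and returns at lactone 12. (R)-4-Benzyl-2-oxazolidinone is N-acylated with methyl 4-chloro-4-oxobutanoate (n-BuLi, THF, −78 °C) to give (R)-4-benzyl-3-(4-methoxy-4-oxobutanoyl)oxazolidin-2-one F1. Its boron enolate (Bu2BOTf, i-Pr2NEt, CH2Cl2, −78 to 0 °C) adds to 14 in an Evans syn-aldol reaction to give methyl (3R,4R)-3-[(R)-4-benzyl-2-oxooxazolidine-3-carbonyl]-4-(4-benzyloxy-3-methoxyphenyl)-4-hydroxybutanoate F2. F2 closes onto its methyl ester (on work-up or with catalytic TsOH) to give the trans lactone imide (R)-4-benzyl-3-[(2R,3R)-2-(4-benzyloxy-3-methoxyphenyl)-5-oxooxolane-3-carbonyl]oxazolidin-2-one F3. LiOH/H2O2 (THF/H2O, 0 °C, acidic work-up to re-close any opened lactone) frees (2R,3R)-2-(4-benzyloxy-3-methoxyphenyl)-5-oxooxolane-3-carboxylic acid F4 and returns the oxazolidinone. BH3·SMe2 (THF, 0 °C) reduces the acid beside the lactone to (4S,5R)-5-(4-benzyloxy-3-methoxyphenyl)-4-(hydroxymethyl)oxolan-2-one F5, which is silylated at once (TIPSCl, imidazole, CH2Cl2) to 12.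

**Step 9.** Hydrogen may be delivered to the wrong face, because the C2 aryl group lies on the face that has to be used. If the palladium is not tempered enough, the benzyl ethers or the benzylic lactone C–O bond may be hydrogenolysed.

The fallback replaces surface hydrogenation by hydride conjugate addition followed by kinetic protonation. It sets out from 18 and returns at 19. LiBH(s-Bu)3 (THF, −78 °C) adds hydride to the benzylidene carbon and gives the lithium enolate of 19, F6. This is protonated at −78 °C by 2,6-di-tert-butyl-4-methylphenol from the face opposite the C3 arm, which again leaves the benzyl group cis to that arm. Benzyl ethers and benzylic C–O bonds are inert to the borohydride.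

**Step 11.** The C2 cation may be captured by the C4 arene in a Friedel–Crafts closure to an aryltetralin. Some of the 2,3-cis ether may also form if closure is not reversible under the mild conditions.

The fallback closes the ring by SN2 at C5, so that no cation is formed and the C2–O bond from the Baeyer–Villiger step is used as it stands. It sets out from diol 20 and returns at 21. TsCl (1.05 equiv), Et3N and DMAP (cat.) in CH2Cl2 at 0 °C sulfonylate the primary hydroxyl selectively to give the primary monotosylate of 20, F7. KOt-Bu in THF at 0 °C then closes the oxolane by Williamson displacement.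

**Step 14.** Over-reduction is the risk: once the para-hydroxyl groups are free, the C2–O1 bond may be hydrogenolysed and the oxolane opened.

The fallback is a non-reductive debenzylation that goes directly from 24 to 25 with no new intermediate. BCl3 with pentamethylbenzene as benzyl-cation scavenger is used in CH2Cl2 at −78 °C and quenched cold, so that the Lewis acid does not ionise C2–O1.

## Further compounds

F1 | step 4 | (R)-4-benzyl-3-(4-methoxy-4-oxobutanoyl)oxazolidin-2-one | COC(=O)CCC(=O)N1[C@H](Cc2ccccc2)COC1=O
F2 | step 4 | methyl (3R,4R)-3-[(R)-4-benzyl-2-oxooxazolidine-3-carbonyl]-4-(4-benzyloxy-3-methoxyphenyl)-4-hydroxybutanoate | COC(=O)C[C@@H](C(=O)N1[C@H](Cc2ccccc2)COC1=O)[C@@H](O)c1ccc(OCc2ccccc2)c(OC)c1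
F3 | step 4 | (R)-4-benzyl-3-[(2R,3R)-2-(4-benzyloxy-3-methoxyphenyl)-5-oxooxolane-3-carbonyl]oxazolidin-2-one | O=C1C[C@@H](C(=O)N2[C@H](Cc3ccccc3)COC2=O)[C@H](c2ccc(OCc3ccccc3)c(OC)c2)O1
F4 | step 4 | (2R,3R)-2-(4-benzyloxy-3-methoxyphenyl)-5-oxooxolane-3-carboxylic acid | O=C1C[C@@H](C(=O)O)[C@H](c2ccc(OCc3ccccc3)c(OC)c2)O1
F5 | step 4 | (4S,5R)-5-(4-benzyloxy-3-methoxyphenyl)-4-(hydroxymethyl)oxolan-2-one | O=C1C[C@@H](CO)[C@H](c2ccc(OCc3ccccc3)c(OC)c2)O1
F6 | step 9 | lithium enolate of 19 | [Li+].[O-]C1=C(Cc2ccc(OCc3ccccc3)c(OC)c2)[C@@H](CO[Si](C(C)C)(C(C)C)C(C)C)[C@H](c2ccc(OCc3ccccc3)c(OC)c2)O1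
F7 | step 11 | primary monotosylate of 20 | Cc1ccc(S(=O)(=O)OC[C@@H](Cc2ccc(OCc3ccccc3)c(OC)c2)[C@@H](CO[Si](C(C)C)(C(C)C)C(C)C)[C@@H](O)c2ccc(OCc3ccccc3)c(OC)c2)cc1
F0 | step 14 | none | none
A1 | alternative 1 | trans,trans conjugate addition–aldol lactone with the dithiane on the future benzylic carbon and the menthyl acetal at the future C5 | COc1cc(C2(SCCCS2)[C@@H]2[C@@H](O[C@H]3C[C@@H](C)CC[C@@H]3C(C)C)OC(=O)[C@H]2[C@@H](O)c2ccc(OCc3ccccc3)c(OC)c2)ccc1OCc1ccccc1
A2 | alternative 1 | (5S)-5-[(1S,2R,5S)-menthyloxy]furan-2(5H)-one | O=C1C=C[C@@H](O[C@H]2C[C@@H](C)CC[C@@H]2C(C)C)O1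
A3 | alternative 1 | 2-(4-benzyloxy-3-methoxyphenyl)-1,3-dithiane | COc1cc(C2SCCCS2)ccc1OCc1ccccc1
A4 | alternative 2 | 2,3-trans-3,4-cis oxolane with both phenols benzylated and the C3 CH2OH as tert-butyldimethylsilyl ether | COc1cc(C[C@@H]2CO[C@@H](c3ccc(OCc4ccccc4)c(OC)c3)[C@@H]2CO[Si](C)(C)C(C)(C)C)ccc1OCc1ccccc1
A5 | alternative 2 | allyl ether of 1-(4-benzyloxy-3-methoxyphenyl)-3-(tert-butyldimethylsilyloxy)-2-iodopropan-1-ol, ether carbon configured as C2 of the target | C=CCO[C@@H](c1ccc(OCc2ccccc2)c(OC)c1)C(I)CO[Si](C)(C)C(C)(C)C
A6 | alternative 2 | 1-benzyloxy-4-iodo-2-methoxybenzene | COc1cc(I)ccc1OCc1ccccc1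
A7 | alternative 3 | 2,6-bis(4-benzyloxy-3-methoxyphenyl)-3-oxabicyclo[3.2.0]hept-6-ene, cis-fused, cyclobutene anti to the C2 aryl group | COc1cc(C2=C[C@H]3[C@H](c4ccc(OCc5ccccc5)c(OC)c4)OC[C@@H]23)ccc1OCc1ccccc1
A8 | alternative 3 | (R)-2-(4-benzyloxy-3-methoxyphenyl)-2,5-dihydrofuran | C1=C[C@H](c2ccc(OCc3ccccc3)c(OC)c2)OC1
A9 | alternative 3 | 1-benzyloxy-4-ethynyl-2-methoxybenzene | C#Cc1ccc(OCc2ccccc2)c(OC)c1
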